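- Both simulated flasks are slow: by 9.6 h the zeta run has turned 47.8 % of its substrate into target and the eta run 43.2 %, and both curves are nearly flat.

| flask | substrate | partner | time |
|---|---|---|---|
| zeta | 50.0 mM | 100 mM |  |
| eta | 100 mM | 100 mM |  |
| epsilon | 320 mM | 100 mM | 9.6 h |

| run | time / h | [target] / mM |
|---|---|---|
| zeta run | 1.2 | 5.9 |
| zeta run | 2.4 | 12.6 |
| zeta run | 3.6 | 18.2 |
| zeta run | 4.8 | 21.0 |
| zeta run | 6.0 | 22.1 |
| zeta run | 7.2 | 23.9 |
| zeta run | 8.4 | 24.4 |
| zeta run | 9.6 | 23.9 |
| eta run | 1.2 | 11.5 |
| eta run | 2.4 | 24.1 |
| eta run | 3.6 | 31.9 |
| eta run | 4.8 | 36.9 |
| eta run | 6.0 | 40.1 |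
| eta run | 7.2 | 41.8 |
| eta run | 8.4 | 42.4 |
| eta run | 9.6 | 43.2 |

(readings scatter by 0.4 mM)

1. reaction order in [substrate] at the outset, round the charge of the zeta run, defined at two percent of the substrate turned into target (one fixed amount of target, the same in the runs compared)
2. target in the epsilon run at 9.6 h, as a share of the substrate charged

- Overall: substrate + partner -> target.
- Constant volume, constant temperature.
- "The second partner" is partner.
- An order is taken over about fifteen percent of the charge, up and down.

- The bench rule says that a first-order flask turns equal shares in equal times, whatever the charge, and it is our zero of the scale. These two shares lie close to it, although c(substrate) doubles between the runs.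
- The rule ends where the share would need more target than the partner charged can give, since one partner goes into each target. At the eta share, that border lies at a substrate charge of 231 mM, and the epsilon charge is 1.38 times this. In epsilon, partner is the limiting reagent, with a ceiling of 31.2 % of the substrate charged.
- So we carry the partner exposure per charge: the natural logarithm of c(partner) charged over c(partner) charged minus target made, divided by c(substrate) charged. It treats partner as pseudo-first-order. At 9.6 h it reads 5.46 M⁻¹ in zeta and 5.66 M⁻¹ in eta, and we take forward the eta reading of this partner exposure per charge.
- Our own reckoning takes the eta value into epsilon and gives 26.1 %, under the ceiling.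
- The forecast says 26.8 % (range 24 % to 28 %) and an order of 0.6 (range 0.42 to 0.95), below one since at fixed target “the richer run gets there sooner”. We put no order of our own beside it.
- The flask gives an order of 0.69, inside the forecast's range, and 23.1 %, below the low end of its range but within the tolerance of the question.

    substrate + partner → intermediate (14.11 M⁻¹ h⁻¹)
    intermediate → target (0.4680 h⁻¹)
    2 partner → lost reagent (13.82 M⁻¹ h⁻¹)
    target + partner → side product (12.92 M⁻¹ h⁻¹)

- Where two percent of the zeta substrate has turned into target, the eta rate over the zeta rate is 1.6, less than the charge ratio of 2.00. By 9.6 h the epsilon run has made 73.8 mM, so its exposure per charge is 4.18 M⁻¹, lower than the eta reading of 5.66 M⁻¹.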